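## Analysis of the target

The target is a tridepside with no stereocentre: three benzene rings joined in a row by two aryl ester bonds. Ring A is a 2,3,4-trimethoxy-6-methylbenzoyl group, ring B a 2-hydroxy-6-methylbenzoyl unit acylated at O4 by ring A, and ring C a 2-hydroxy-6-methylbenzoic acid acylated at O4 by ring B. Both ester carbonyls lie between two ortho substituents (OMe/CH3 on ring A, OH/CH3 on ring B), so acyl transfer at these carbons is hindered. Once made, the aryl esters are activated esters that do not tolerate hydroxide, alkoxide, amines or warm phenoxide, so the ring C acid must be unmasked without hydrolysis. Rings B and C each carry two oxygens of which only O4 is to be acylated, so the oxygens must be told apart. The strategy rests on ring B: O2 and O4 flank C3–H, and C1(CO2Ar)–C6(CH3)–C5(H) is a contiguous carbon edge. This is the pattern formed when a vinylketene (C4, C1, C6, C5) combines with a silyl ynol ether (C3, C2), with O4 arriving as a free phenol and O2 as a silyl ether.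

## Retrosynthetic reasoning

**Unmasking.** Target 31 is traced back to 30 by hydrogenolysis of the benzyl ester and benzyl ether of ring C, the one deprotection that leaves two aryl esters alone. Compound 30 comes from 29 by desilylation at O2 of ring B. The silyl group is there because the ring-forming step delivers it, and its removal is orthogonal to the benzyl groups.

**Ester between rings A and B.** The acyl C–O bond is cut to give phenol 23 and acid chloride 28, made in the flask from acid 27. Phenol 23 has a single free hydroxyl, flanked by two ring hydrogens, so no site selectivity is needed. The hindered partner is the electrophile, which can be activated strongly.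

**Ring A acid.** Acid 27 is cut at the aryl–carboxyl bond to aryllithium 26, bromide 25 and arene 24. Arene 24 has only one kind of open position, so the substitution pattern is fixed by the starting material.

**Ring B (key disconnection).** In 23, bonds C1–C2 and C3–C4 are cut to release C2–C3 as ynol ether 18. Bonds C4–C5 and C1–C6 are cut so that the other four ring carbons come from diazo keto ester 13 by way of 19, 20, 21 and 22. The cut is made here because the C1 ester of 23, wedged between OSi and CH3, is the most hindered bond of the molecule. In 13 that ester already exists, as the ester of an open-chain acyl group. The forward step must generate ketene 19 by Wolff rearrangement, join it to 18 in the right orientation, and carry 20 through ring opening and ring closure to the arene.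

**Diazo keto ester.** Compound 13 is cut between the diazo carbon and the ketone carbon: oxidation of aldol adduct 12, which comes from diazoacetate 9 (as its lithio derivative 11) and aldehyde 10. Direct C-acylation of 9 was set aside. Acylation of a diazoacetate is slow and releases acid, and an unsaturated acylating agent would also act as a dipolarophile toward the diazo group. Addition to an aldehyde at low temperature followed by neutral oxidation avoids all three problems.

**Ester between rings B and C.** Diazoacetate 9 is traced through 8 and 7 to bromoacetate 6 and then to phenol 5. The ester C–O bond is thus made by acylating an unhindered phenol with a two-carbon acyl group, before ring B exists.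

**Ring C.** Phenol 5 comes from purchased acid 1 through 2, 3 and 4. The order follows reactivity: the carboxylate is benzylated first, the more reactive O4 is parked as an allyl ether, the chelated O2 is benzylated, and O4 is released. O2 must be capped because a free phenol would intercept ketene 19.

**Ynol ether.** Compound 18 is cut at O–Si into ynolate 17 and silyl chloride 15. Ynolate 17 arises by cycloreversion of lithiated isoxazole 16, made from 14.

## Alternatives that were turned down

**Alternative 1:** Ring A is disconnected at C1–C6 and C3–C4 into methyl 4-methoxyacetoacetate A2 and methyl crotonate A3. In the forward step the enolate of A2 adds to the β-carbon of A3, and the methoxy-bearing carbon then closes onto the crotonate ester. The product is the cyclohexane-1,3-dione, drawn as its enol, methyl trans-4-hydroxy-3-methoxy-6-methyl-2-oxocyclohex-3-ene-1-carboxylate A1.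
- For: the reagents are cheap, the Michael–Claisen sequence is a classical and dependable reaction class, and every ring A substituent is placed unambiguously. On reliability of the key step it is stronger than the chosen route.
- Against: it builds the one ring that needs no building. Arene 24 already carries the three methoxy groups and the methyl group, and reaches acid 27 in two steps. A1 would still need dehydrogenation to the arene, two O-methylations (one at a chelated hydroxyl) and saponification of a di-ortho-substituted ester.
- Comparison: it contributes nothing to the two depside bonds or to the differentiation of the ring B oxygens. The chosen strategy spends its key step on those problems.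

**Alternative 2:** Ring B is disconnected at the aldol bond C1–C6 and at the ester C–O bond, leading to phenol 2 and 6-(2,4-dioxopentyl)-2,2-dimethyl-4H-1,3-dioxin-4-one A5. Heating A5 releases the acylketene 3,5,7-trioxooct-1-en-1-one A6. The 4-OH of 2 adds to A6 to give benzyl 2-hydroxy-6-methyl-4-[(3,5,7-trioxooctanoyl)oxy]benzoate A7. Dehydrating aldol closure of A7 then gives benzyl 4-[(2,4-dihydroxy-6-methylbenzoyl)oxy]-2-hydroxy-6-methylbenzoate A4.
- For: like the chosen route it makes the hindered ester before the ring exists, here by capture of ketene A6. It needs no protection of ring C beyond the benzyl ester, so it is shorter, and the reaction class is well established. On step economy and precedent it is stronger.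
- Against: A7 is an aryl ester, hence an activated one, of an enolisable polyketone. Under the base that normally drives the aromatisation, Claisen-type closure with expulsion of the aryloxide and simple ester cleavage compete with the aldol. A4 also carries three free phenols, so the ring A acylation depends on the non-chelated 4-OH of ring B reacting faster than two chelated hydroxyls.
- Comparison: the chosen strategy forms ring B under neutral conditions (light, then heat) with no enolisable polyketone, and delivers the two ring B oxygens differentiated, so the later acylation has one possible site.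

**Alternative 3:** The aryl–carbonyl bond of ring A and the ester C–O bond are cut together. The pieces are 1-iodo-2,3,4-trimethoxy-6-methylbenzene A9, carbon monoxide A11 and the didepside phenol benzyl 2-(benzyloxy)-4-{[2-(benzyloxy)-4-hydroxy-6-methylbenzoyl]oxy}-6-methylbenzoate A10. Zerovalent palladium inserts into A9, A11 inserts, and the phenoxide of A10 captures the acyl group. The product is the tribenzyl-protected target, benzyl 2-(benzyloxy)-4-{[2-(benzyloxy)-6-methyl-4-(2,3,4-trimethoxy-6-methylbenzoyloxy)benzoyl]oxy}-6-methylbenzoate A8.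
- For: it is convergent, it avoids making and activating a hindered acid, and A8 needs only one hydrogenolysis where the chosen route needs desilylation plus hydrogenolysis. On the end game it is stronger.
- Against: A9 is electron-rich and di-ortho-substituted, so oxidative addition and capture of the hindered acyl group are slow. The base and heat of aryloxycarbonylation expose the aryl ester of A10 to phenoxide exchange.
- Comparison: it only replaces the least problematic bond formation (step 13). A10, with the truly hindered ring B ester, would still have to be made by classical esterification. The chosen strategy addresses that bond and the ring B oxygen pattern in one step.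

Key step: step 10

## Route

Assumption: compounds 1, 10, 14, 15 and 24 are taken as purchasable. Compound 12 is made and used as a racemate, because its only stereocentre disappears in step 8.

**Step 1**
Reactants: 1 orsellinic acid (2,4-dihydroxy-6-methylbenzoic acid)
Product: 2 benzyl 2,4-dihydroxy-6-methylbenzoate
Conditions: BnBr (1.05 equiv), KHCO3, DMF, rt
Reagents that add atoms: benzyl bromide, BrCc1ccccc1
Why: Carboxylate O-alkylation (SN2); hydrogencarbonate deprotonates only the carboxylic acid, so both phenols stay free, and room temperature avoids decarboxylation of the acid.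

**Step 2**
Reactants: 2 benzyl 2,4-dihydroxy-6-methylbenzoate
Product: 3 benzyl 4-(allyloxy)-2-hydroxy-6-methylbenzoate
Conditions: allyl bromide (1.05 equiv), K2CO3, acetone, rt
Reagents that add atoms: allyl bromide, C=CCBr
Why: Williamson ether synthesis; the 4-OH, para to the ester and not hydrogen-bonded, is the more acidic and accessible phenol, while the 2-OH is held by a hydrogen bond to the ester carbonyl, so monoalkylation at O4 is expected.

**Step 3**
Reactants: 3 benzyl 4-(allyloxy)-2-hydroxy-6-methylbenzoate
Product: 4 benzyl 4-(allyloxy)-2-(benzyloxy)-6-methylbenzoate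
Conditions: BnBr, K2CO3, DMF, 60 °C
Reagents that add atoms: benzyl bromide, BrCc1ccccc1
Why: Williamson ether synthesis under more forcing conditions alkylates the chelated 2-OH; the allyl ether and the benzyl ester are inert to carbonate at this temperature.

**Step 4**
Reactants: 4 benzyl 4-(allyloxy)-2-(benzyloxy)-6-methylbenzoate
Product: 5 benzyl 2-(benzyloxy)-4-hydroxy-6-methylbenzoate
Conditions: Pd(PPh3)4 (5 mol%), morpholine, THF, rt
Reagents that add atoms: none
Why: Tsuji–Trost deallylation; zerovalent palladium ionises the allyl aryl ether to a π-allyl complex and morpholine takes up the allyl group, while benzyl ether and benzyl ester are not touched.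

**Step 5**
Reactants: 5 benzyl 2-(benzyloxy)-4-hydroxy-6-methylbenzoate
Product: 6 benzyl 2-(benzyloxy)-4-[(bromoacetyl)oxy]-6-methylbenzoate
Conditions: BrCH2COBr (1.1 equiv), pyridine (1.1 equiv), CH2Cl2, 0 °C
Reagents that add atoms: bromoacetyl bromide, BrCC(Br)=O
Why: O-acylation of an unhindered phenol with an acyl bromide; this creates the later ring B to ring C ester bond while its acyl carbon still carries only a CH2 group.

**Step 6**
Reactants: 6 benzyl 2-(benzyloxy)-4-[(bromoacetyl)oxy]-6-methylbenzoate
Product: 9 benzyl 2-(benzyloxy)-4-[(diazoacetyl)oxy]-6-methylbenzoate, via N-alkyl ditosylhydrazine 7 (not isolated), via glyoxylate tosylhydrazone 8 (not isolated)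
Conditions: TsNHNHTs (2 equiv), DBU (5 equiv), THF, 0 °C, short reaction time
Reagents that add atoms: N,N'-ditosylhydrazine, Cc1ccc(cc1)S(=O)(=O)NNS(=O)(=O)c1ccc(C)cc1
Why: N-alkylation of the ditosylhydrazine anion by the bromoacetate, then two base-induced losses of sulfinate (the second a Bamford–Stevens-type elimination) give the diazoacetate, a standard conversion of bromoacetates; the short time at 0 °C spares the aryl ester.

**Step 7**
Reactants: 9 benzyl 2-(benzyloxy)-4-[(diazoacetyl)oxy]-6-methylbenzoate; 10 methacrolein (2-methylprop-2-enal)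
Product: 12 benzyl 2-(benzyloxy)-4-[(2-diazo-3-hydroxy-4-methylpent-4-enoyl)oxy]-6-methylbenzoate (racemic), via lithiated diazoacetate 11 (not isolated)
Conditions: LiN(iPr)2 (LDA, 1.05 equiv), THF, −78 °C; then 10; AcOH quench at −78 °C
Reagents that add atoms: none
Why: Aldol-type 1,2-addition of a lithiated diazoacetate to an aldehyde; at −78 °C the hard carbanion attacks the carbonyl carbon and not the β-carbon of the enal. The new carbinol centre forms without control (racemate) and is removed in step 8.

**Step 8**
Reactants: 12 benzyl 2-(benzyloxy)-4-[(2-diazo-3-hydroxy-4-methylpent-4-enoyl)oxy]-6-methylbenzoate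
Product: 13 benzyl 2-(benzyloxy)-4-[(2-diazo-4-methyl-3-oxopent-4-enoyl)oxy]-6-methylbenzoate
Conditions: IBX (2-iodoxybenzoic acid, 1.5 equiv), DMSO, rt
Reagents that add atoms: none
Why: Oxidation of a β-hydroxy α-diazo ester to the α-diazo β-keto ester with 2-iodoxybenzoic acid, a neutral oxidant that leaves the diazo group, the alkene and the benzyl groups alone.

**Step 9**
Reactants: 14 3-phenylisoxazole; 15 chlorotriisopropylsilane
Product: 18 (triisopropylsilyloxy)ethyne, via 5-lithio-3-phenylisoxazole 16 (not isolated), via lithium ethynolate 17 (not isolated)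
Conditions: n-BuLi (1.0 equiv), THF, −78 °C to −50 °C; then 15, −78 °C to 0 °C; pentane work-up, rapid chromatography
Reagents that add atoms: none
Why: Deprotonation at C5 of the isoxazole gives 16, which undergoes cycloreversion (cleavage of N–O and C3–C4) to the nitrile and ynolate 17, a known way to generate ynolates. O-silylation of ynolates with the bulky silyl chloride is the standard route to silyl ynol ethers.

**Step 10**
Reactants: 13 benzyl 2-(benzyloxy)-4-[(2-diazo-4-methyl-3-oxopent-4-enoyl)oxy]-6-methylbenzoate; 18 (triisopropylsilyloxy)ethyne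
Product: 23 benzyl 2-(benzyloxy)-4-{[4-hydroxy-6-methyl-2-(triisopropylsilyloxy)benzoyl]oxy}-6-methylbenzoate, via vinylketene 19 (not isolated), via cyclobutenone 20 (not isolated), via dienylketene 21 (not isolated), via cyclohexadienone 22 (not isolated)
Conditions: 18 (3 equiv), hν (300 nm, Pyrex), degassed ClCH2CH2Cl (0.03 M), rt until 13 is consumed; then 80 °C
Reagents that add atoms: none
Why: Proposed new method: irradiation of the 2-diazo-1,3-dicarbonyl unit of 13 should expel N2 while the isopropenyl group shifts from the ketone carbon to the diazo carbon (Wolff rearrangement; in diazo keto esters the carbon substituent of the ketone migrates in preference to the aryloxy group), forming bond C1–C6 and giving vinylketene 19, whose ketene α-carbon carries the aryl ester. The nucleophilic CH carbon of ynol ether 18 attacks the ketene carbonyl carbon and the silyloxy carbon closes on the ester-stabilised enolate carbon, a polar (2+2) cycloaddition that makes bonds C3–C4 and C1–C2 in cyclobutenone 20. At 80 °C the four-membered ring opens by conrotatory four-electron electrocyclic cleavage of C1–C4 to dienylketene 21, and ring B is closed by thermal disrotatory six-electron electrocyclization between the ketene carbon and the terminal CH2 (bond C4–C5), after which dienone 22 tautomerises to the phenol. The closest known reaction is the second-generation Danheiser benzannulation, in which α'-diazo enones are photolysed with silyloxyalkynes, together with the Wolff rearrangement of α-diazo β-keto esters; new is the use of a diazo keto ester so that the ketene already carries the ester. No stereocentre results: the quaternary carbon of 20 is racemic and becomes sp2 on ring opening. The step needs regioselective (2+2) union, which the polarisation of 18 (electron-rich CH terminus) and of the ketene (electrophilic central carbon) secures, so that the ketene oxygen ends as the free 4-OH and the silyloxy carbon as C2. It also needs the isopropenyl group to turn inward on ring opening; since opening is reversible and only the (Z)-dienylketene can close irreversibly to the arene, the productive isomer should be drained. Running the photolysis to completion at room temperature before heating keeps the product phenol from meeting ketene 19.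

**Step 11**
Reactants: 24 3,4,5-trimethoxytoluene
Product: 25 2-bromo-3,4,5-trimethoxytoluene (1-bromo-2,3,4-trimethoxy-6-methylbenzene)
Conditions: NBS (1.05 equiv), MeCN, rt
Reagents that add atoms: N-bromosuccinimide, O=C1CCC(=O)N1Br
Why: Electrophilic aromatic bromination; the two open positions of 24 are equivalent and activated by ortho and para methoxy groups, so a single monobromide is expected.

**Step 12**
Reactants: 25 2-bromo-3,4,5-trimethoxytoluene
Product: 27 2,3,4-trimethoxy-6-methylbenzoic acid, via aryllithium 26 (not isolated)
Conditions: n-BuLi, THF, −78 °C; CO2; then aq. HCl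
Reagents that add atoms: carbon dioxide, O=C=O
Why: Bromine–lithium exchange followed by carboxylation of the aryllithium, which places the carboxyl group exactly where the bromine was.

**Step 13**
Reactants: 27 2,3,4-trimethoxy-6-methylbenzoic acid; 23 benzyl 2-(benzyloxy)-4-{[4-hydroxy-6-methyl-2-(triisopropylsilyloxy)benzoyl]oxy}-6-methylbenzoate
Product: 29 benzyl 2-(benzyloxy)-6-methyl-4-{[6-methyl-4-(2,3,4-trimethoxy-6-methylbenzoyloxy)-2-(triisopropylsilyloxy)benzoyl]oxy}benzoate, via acid chloride 28 (not isolated)
Conditions: (COCl)2, DMF (cat.), CH2Cl2, 0 °C to rt, evaporate; then 23, Et3N, DMAP (cat.), CH2Cl2, 0 °C to rt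
Reagents that add atoms: none
Why: Acyl chloride formation followed by DMAP-catalysed O-acylation; 23 has one free hydroxyl, flanked by two ring hydrogens, and the di-ortho-substituted acyl chloride should react through its acylpyridinium ion.

**Step 14**
Reactants: 29 benzyl 2-(benzyloxy)-6-methyl-4-{[6-methyl-4-(2,3,4-trimethoxy-6-methylbenzoyloxy)-2-(triisopropylsilyloxy)benzoyl]oxy}benzoate
Product: 30 benzyl 2-(benzyloxy)-4-{[2-hydroxy-6-methyl-4-(2,3,4-trimethoxy-6-methylbenzoyloxy)benzoyl]oxy}-6-methylbenzoate
Conditions: Bu4NF (1.2 equiv), AcOH (1.5 equiv), THF, 0 °C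
Reagents that add atoms: none
Why: Fluoride-induced cleavage of an aryl silyl ether; the acetic acid buffer protonates the phenoxide at once, so that it cannot attack the aryl esters.

**Step 15**
Reactants: 30 benzyl 2-(benzyloxy)-4-{[2-hydroxy-6-methyl-4-(2,3,4-trimethoxy-6-methylbenzoyloxy)benzoyl]oxy}-6-methylbenzoate
Product: 31 2-hydroxy-4-{[2-hydroxy-6-methyl-4-(2,3,4-trimethoxy-6-methylbenzoyloxy)benzoyl]oxy}-6-methylbenzoic acid (target)
Conditions: H2 (1 atm), Pd/C (10% palladium on carbon), EtOAc, rt
Reagents that add atoms: none
Why: Hydrogenolysis of the benzyl ester and the benzyl aryl ether; aryl esters, methyl ethers and the arenes are inert under these conditions.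

## Compound list

1 | orsellinic acid (2,4-dihydroxy-6-methylbenzoic acid) | Cc1cc(O)cc(O)c1C(=O)O | starting material
2 | benzyl 2,4-dihydroxy-6-methylbenzoate | Cc1cc(O)cc(O)c1C(=O)OCc1ccccc1 | intermediate
3 | benzyl 4-(allyloxy)-2-hydroxy-6-methylbenzoate | Cc1cc(OCC=C)cc(O)c1C(=O)OCc1ccccc1 | intermediate
4 | benzyl 4-(allyloxy)-2-(benzyloxy)-6-methylbenzoate | Cc1cc(OCC=C)cc(OCc2ccccc2)c1C(=O)OCc1ccccc1 | intermediate
5 | benzyl 2-(benzyloxy)-4-hydroxy-6-methylbenzoate | Cc1cc(O)cc(OCc2ccccc2)c1C(=O)OCc1ccccc1 | intermediate
6 | benzyl 2-(benzyloxy)-4-[(bromoacetyl)oxy]-6-methylbenzoate | Cc1cc(OC(=O)CBr)cc(OCc2ccccc2)c1C(=O)OCc1ccccc1 | intermediate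
7 | benzyl 2-(benzyloxy)-4-({[1,2-bis(4-methylbenzenesulfonyl)hydrazinyl]acetyl}oxy)-6-methylbenzoate (N-alkyl ditosylhydrazine) | Cc1cc(OC(=O)CN(NS(=O)(=O)c2ccc(C)cc2)S(=O)(=O)c2ccc(C)cc2)cc(OCc2ccccc2)c1C(=O)OCc1ccccc1 | intermediate (not isolated)
8 | benzyl 2-(benzyloxy)-6-methyl-4-({[2-(4-methylbenzenesulfonyl)hydrazinylidene]acetyl}oxy)benzoate (glyoxylate tosylhydrazone) | Cc1cc(OC(=O)C=NNS(=O)(=O)c2ccc(C)cc2)cc(OCc2ccccc2)c1C(=O)OCc1ccccc1 | intermediate (not isolated)
9 | benzyl 2-(benzyloxy)-4-[(diazoacetyl)oxy]-6-methylbenzoate | Cc1cc(OC(=O)C=[N+]=[N-])cc(OCc2ccccc2)c1C(=O)OCc1ccccc1 | intermediate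
10 | methacrolein (2-methylprop-2-enal) | C=C(C)C=O | starting material
11 | C-lithio derivative of 9 (lithiated diazoacetate) | [Li]C(=[N+]=[N-])C(=O)Oc1cc(C)c(C(=O)OCc2ccccc2)c(OCc2ccccc2)c1 | intermediate (not isolated)
12 | benzyl 2-(benzyloxy)-4-[(2-diazo-3-hydroxy-4-methylpent-4-enoyl)oxy]-6-methylbenzoate (racemic) | C=C(C)C(O)C(=[N+]=[N-])C(=O)Oc1cc(C)c(C(=O)OCc2ccccc2)c(OCc2ccccc2)c1 | intermediate
13 | benzyl 2-(benzyloxy)-4-[(2-diazo-4-methyl-3-oxopent-4-enoyl)oxy]-6-methylbenzoate | C=C(C)C(=O)C(=[N+]=[N-])C(=O)Oc1cc(C)c(C(=O)OCc2ccccc2)c(OCc2ccccc2)c1 | intermediate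
14 | 3-phenylisoxazole | c1ccc(cc1)-c1ccon1 | starting material
15 | chlorotriisopropylsilane | CC(C)[Si](Cl)(C(C)C)C(C)C | starting material
16 | 5-lithio-3-phenylisoxazole | [Li]c1cc(-c2ccccc2)no1 | intermediate (not isolated)
17 | lithium ethynolate | [Li+].[O-]C#C | intermediate (not isolated)
18 | (triisopropylsilyloxy)ethyne | C#CO[Si](C(C)C)(C(C)C)C(C)C | intermediate
19 | benzyl 2-(benzyloxy)-6-methyl-4-{[3-methyl-2-(oxomethylidene)but-3-enoyl]oxy}benzoate (vinylketene) | C=C(C)C(=C=O)C(=O)Oc1cc(C)c(C(=O)OCc2ccccc2)c(OCc2ccccc2)c1 | intermediate (not isolated)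
20 | 3-(benzyloxy)-4-(benzyloxycarbonyl)-5-methylphenyl 4-oxo-1-(prop-1-en-2-yl)-2-(triisopropylsilyloxy)cyclobut-2-ene-1-carboxylate (racemic cyclobutenone) | O=C1C=C(O[Si](C(C)C)(C(C)C)C(C)C)C1(C(C)=C)C(=O)Oc1cc(C)c(C(=O)OCc2ccccc2)c(OCc2ccccc2)c1 | intermediate (not isolated)
21 | 3-(benzyloxy)-4-(benzyloxycarbonyl)-5-methylphenyl (2Z)-5-oxo-2-(prop-1-en-2-yl)-3-(triisopropylsilyloxy)penta-2,4-dienoate (dienylketene) | O=C=C/C(O[Si](C(C)C)(C(C)C)C(C)C)=C(\C(C)=C)C(=O)Oc1cc(C)c(C(=O)OCc2ccccc2)c(OCc2ccccc2)c1 | intermediate (not isolated)
22 | 3-(benzyloxy)-4-(benzyloxycarbonyl)-5-methylphenyl 2-methyl-4-oxo-6-(triisopropylsilyloxy)cyclohexa-1,5-diene-1-carboxylate (cyclohexadienone) | O=C1C=C(O[Si](C(C)C)(C(C)C)C(C)C)C(C(=O)Oc2cc(C)c(C(=O)OCc3ccccc3)c(OCc3ccccc3)c2)=C(C)C1 | intermediate (not isolated)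
23 | benzyl 2-(benzyloxy)-4-{[4-hydroxy-6-methyl-2-(triisopropylsilyloxy)benzoyl]oxy}-6-methylbenzoate | Cc1cc(O)cc(O[Si](C(C)C)(C(C)C)C(C)C)c1C(=O)Oc1cc(C)c(C(=O)OCc2ccccc2)c(OCc2ccccc2)c1 | intermediate
24 | 3,4,5-trimethoxytoluene | COc1cc(C)cc(OC)c1OC | starting material
25 | 2-bromo-3,4,5-trimethoxytoluene | COc1cc(C)c(Br)c(OC)c1OC | intermediate
26 | (2,3,4-trimethoxy-6-methylphenyl)lithium | COc1cc(C)c([Li])c(OC)c1OC | intermediate (not isolated)
27 | 2,3,4-trimethoxy-6-methylbenzoic acid | COc1cc(C)c(C(=O)O)c(OC)c1OC | intermediate
28 | 2,3,4-trimethoxy-6-methylbenzoyl chloride | COc1cc(C)c(C(=O)Cl)c(OC)c1OC | intermediate (not isolated)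
29 | benzyl 2-(benzyloxy)-6-methyl-4-{[6-methyl-4-(2,3,4-trimethoxy-6-methylbenzoyloxy)-2-(triisopropylsilyloxy)benzoyl]oxy}benzoate | COc1cc(C)c(C(=O)Oc2cc(C)c(C(=O)Oc3cc(C)c(C(=O)OCc4ccccc4)c(OCc4ccccc4)c3)c(O[Si](C(C)C)(C(C)C)C(C)C)c2)c(OC)c1OC | intermediate
30 | benzyl 2-(benzyloxy)-4-{[2-hydroxy-6-methyl-4-(2,3,4-trimethoxy-6-methylbenzoyloxy)benzoyl]oxy}-6-methylbenzoate | COc1cc(C)c(C(=O)Oc2cc(C)c(C(=O)Oc3cc(C)c(C(=O)OCc4ccccc4)c(OCc4ccccc4)c3)c(O)c2)c(OC)c1OC | intermediate
31 | 2-hydroxy-4-{[2-hydroxy-6-methyl-4-(2,3,4-trimethoxy-6-methylbenzoyloxy)benzoyl]oxy}-6-methylbenzoic acid | COc1cc(C)c(C(=O)Oc2cc(C)c(C(=O)Oc3cc(C)c(C(=O)O)c(O)c3)c(O)c2)c(OC)c1OC | target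

## Step count and risk

Total: 15 steps. Longest linear sequence: 12 steps (steps 1 to 8, 10, 13, 14, 15, from orsellinic acid). Steps 9, 11 and 12 are side branches.

**Step 10 (key step, proposed new method).** Several things can go wrong. Periselectivity may be lost: the zwitterion from 19 and 18 may close through the ester oxygen instead of carbon, or the ester instead of the isopropenyl group may turn inward on ring opening, diverting material to pyranones. Ketene intermediates may be captured by nucleophiles. The aryl esters may undergo photo-Fries rearrangement if short-wavelength light reaches them. Ynol ether 18 may isomerise by 1,3-silyl shift before it is consumed.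

The fallback gives up the benzannulation and uses classical depside chemistry. It sets out from 2, 5 and 27 and rejoins the route at 30. Phenol 2 is acylated at its non-chelated 4-OH with acid chloride 28 (from 27 as in step 13; Et3N, DMAP, CH2Cl2) to give benzyl 2-hydroxy-6-methyl-4-[(2,3,4-trimethoxy-6-methylbenzoyl)oxy]benzoate F1. Hydrogenolysis (H2, Pd/C, EtOAc) frees 2-hydroxy-6-methyl-4-[(2,3,4-trimethoxy-6-methylbenzoyl)oxy]benzoic acid F2. F2 is then condensed with the 4-OH of 5 using (CF3CO)2O in toluene at rt, the classical coupling of ortho-hydroxybenzoic acids with phenols, to give 30.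

**Step 9.** The unhindered parent ynolate 17 may be silylated at carbon, which leads to a silylketene, in competition with O-silylation. The alkyllithium or 17 may also add to the liberated nitrile if the deprotonation is not clean. The fallback changes the source of the ynolate. It sets out from 15 and comes back at 18. Acetylene in THF at −78 °C is converted with n-BuLi into lithium acetylide F3. This is oxidised with lithium tert-butyl peroxide (LiOOtBu, from tBuOOH and LiN(SiMe3)2) to ynolate 17, which is silylated with 15 as before. The weak point of this variant is disproportionation of the monolithium acetylide on warming.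

**Step 7.** The lithiated aryl diazoacetate 11 may condense with itself or lose aryloxide before the aldehyde arrives, and the enal may polymerise. The fallback installs the diazo group last. It sets out from 5 and comes back at 13, leaving out 6, 9 and 12. Meldrum's acid is C-acylated with methacryloyl chloride (pyridine, CH2Cl2, 0 °C) to 5-(1-hydroxy-2-methylprop-2-en-1-ylidene)-2,2-dimethyl-1,3-dioxane-4,6-dione F4. Heating F4 with 5 in toluene at 90 °C, with loss of acetone and carbon dioxide, gives the β-keto ester benzyl 2-(benzyloxy)-6-methyl-4-[(4-methyl-3-oxopent-4-enoyl)oxy]benzoate F5. Regitz diazo transfer (4-acetamidobenzenesulfonyl azide, Et3N, MeCN, 0 °C) then converts F5 into 13.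

**Step 14.** While the basic fluoride reagent is present, phenoxide may transfer acyl groups between the depside esters (transesterification, acyl migration). The fallback reverses the order of the two deprotections and removes silicon under acid. It sets out from 29 and comes back at 31. Hydrogenolysis of 29 (H2, Pd/C, EtOAc) gives 2-hydroxy-6-methyl-4-{[6-methyl-4-(2,3,4-trimethoxy-6-methylbenzoyloxy)-2-(triisopropylsilyloxy)benzoyl]oxy}benzoic acid F6. F6 is desilylated with HF·pyridine in THF at 0 °C, where no free phenoxide arises, to give 31.

## Further compounds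

F1 | step 10 | benzyl 2-hydroxy-6-methyl-4-[(2,3,4-trimethoxy-6-methylbenzoyl)oxy]benzoate | COc1cc(C)c(C(=O)Oc2cc(C)c(C(=O)OCc3ccccc3)c(O)c2)c(OC)c1OC
F2 | step 10 | 2-hydroxy-6-methyl-4-[(2,3,4-trimethoxy-6-methylbenzoyl)oxy]benzoic acid | COc1cc(C)c(C(=O)Oc2cc(C)c(C(=O)O)c(O)c2)c(OC)c1OC
F3 | step 9 | lithium acetylide | [Li]C#C
F4 | step 7 | 5-(1-hydroxy-2-methylprop-2-en-1-ylidene)-2,2-dimethyl-1,3-dioxane-4,6-dione | C=C(C)C(O)=C1C(=O)OC(C)(C)OC1=O
F5 | step 7 | benzyl 2-(benzyloxy)-6-methyl-4-[(4-methyl-3-oxopent-4-enoyl)oxy]benzoate | C=C(C)C(=O)CC(=O)Oc1cc(C)c(C(=O)OCc2ccccc2)c(OCc2ccccc2)c1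
F6 | step 14 | 2-hydroxy-6-methyl-4-{[6-methyl-4-(2,3,4-trimethoxy-6-methylbenzoyloxy)-2-(triisopropylsilyloxy)benzoyl]oxy}benzoic acid | COc1cc(C)c(C(=O)Oc2cc(C)c(C(=O)Oc3cc(C)c(C(=O)O)c(O)c3)c(O[Si](C(C)C)(C(C)C)C(C)C)c2)c(OC)c1OC
A1 | alternative 1 | methyl trans-4-hydroxy-3-methoxy-6-methyl-2-oxocyclohex-3-ene-1-carboxylate (racemic, one enantiomer drawn) | C[C@@H]1CC(O)=C(OC)C(=O)[C@H]1C(=O)OC
A2 | alternative 1 | methyl 4-methoxyacetoacetate | COCC(=O)CC(=O)OC
A3 | alternative 1 | methyl crotonate | C/C=C/C(=O)OC
A4 | alternative 2 | benzyl 4-[(2,4-dihydroxy-6-methylbenzoyl)oxy]-2-hydroxy-6-methylbenzoate | Cc1cc(O)cc(O)c1C(=O)Oc1cc(C)c(C(=O)OCc2ccccc2)c(O)c1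
A5 | alternative 2 | 6-(2,4-dioxopentyl)-2,2-dimethyl-4H-1,3-dioxin-4-one | CC(=O)CC(=O)CC1=CC(=O)OC(C)(C)O1
A6 | alternative 2 | 3,5,7-trioxooct-1-en-1-one (acylketene) | CC(=O)CC(=O)CC(=O)C=C=O
A7 | alternative 2 | benzyl 2-hydroxy-6-methyl-4-[(3,5,7-trioxooctanoyl)oxy]benzoate | CC(=O)CC(=O)CC(=O)CC(=O)Oc1cc(C)c(C(=O)OCc2ccccc2)c(O)c1
A8 | alternative 3 | benzyl 2-(benzyloxy)-4-{[2-(benzyloxy)-6-methyl-4-(2,3,4-trimethoxy-6-methylbenzoyloxy)benzoyl]oxy}-6-methylbenzoate | COc1cc(C)c(C(=O)Oc2cc(C)c(C(=O)Oc3cc(C)c(C(=O)OCc4ccccc4)c(OCc4ccccc4)c3)c(OCc4ccccc4)c2)c(OC)c1OC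
A9 | alternative 3 | 1-iodo-2,3,4-trimethoxy-6-methylbenzene | COc1cc(C)c(I)c(OC)c1OC
A10 | alternative 3 | benzyl 2-(benzyloxy)-4-{[2-(benzyloxy)-4-hydroxy-6-methylbenzoyl]oxy}-6-methylbenzoate | Cc1cc(O)cc(OCc2ccccc2)c1C(=O)Oc1cc(C)c(C(=O)OCc2ccccc2)c(OCc2ccccc2)c1
A11 | alternative 3 | carbon monoxide | [C-]#[O+]
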